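Remark on the chemistry: the target has no stereocentre and no stereogenic double bond (the prenyl alkene carries two methyl groups on one carbon), so it is achiral and the structure as drawn is its only stereoisomer.

Compound numbers are those of the steps and of the compound list below.

## Analysis of the target

Target 19 is a flavonol: a 4H-chromen-4-one (benzo ring A fused to pyranone ring C) with an aryl ring B on C2 and a hydroxyl on C3. Ring A carries a catechol at C6/C7. Ring B carries a free 4'-hydroxyl and, next to it on C3', a 3-methylbut-2-enyl (prenyl) ether. There is no stereocentre, so the problems are regiochemistry and functional-group tolerance. The prenyl aryl ether is the sensitive group: it ionises in strong acid, is reduced by hydrogenation, is epoxidised by electrophilic oxidants and can be ionised by palladium(0). The free catechol and the 3-hydroxypyranone are air-sensitive under base. The difficulty is that five peripheral oxygens must end as four free hydroxyls and one ether, so the two B-ring oxygens must be told apart and every protecting group must leave without hydrogenolysis, strong Lewis acid or oxidant. The usual oxidative ways of installing the C3 oxygen also collide with the alkene. The strategy rests on C2: it is at the carbonyl oxidation level and is bonded only to O1, C3 and C1', so it can be carbon monoxide 15 inserted between an aryl halide carbon (C1') and the enolate carbon (C3) of an A-ring ketone that already holds O1, C4 and the C3 oxygen.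

## Retrosynthetic reasoning

**19 from 18.** The four O–CH2OMe acetal bonds are cut last. Methoxymethyl groups are chosen because they survive amine base, heat and palladium, and leave under mild Brønsted acid through an oxocarbenium ion that forms far more easily than a prenyl cation. Benzyl ethers are excluded at this stage because hydrogenolysis would reduce the alkene. Methyl ethers are excluded because their cleavage needs boron or aluminium halides.

**18 from 8, 14 and 15.** Ring C is opened at three bonds that meet at C2: C2–C1', C2–C3 and O1–C2. This removes the single carbon C2 as carbon monoxide 15 and leaves two aromatic pieces of similar size. Ketone 8 holds ring A, C4, C3 with its protected oxygen, and the free ortho phenol that becomes O1. Bromide 14 holds ring B with its two oxygens already differentiated. Cutting here rather than at C3–C4 or C4–C4a keeps every oxygen at its final oxidation level, so no oxidation is needed once the prenyl group is present. The forward reaction has to insert 15 into the aryl–palladium bond before the enolate can arylate directly, and it has to transfer the aroyl group to C3. Transfer to the phenol oxygen is harmless, because base moves the acyl group from oxygen to carbon and both paths meet at diketone 16. Addition of the phenol to the new carbonyl gives hemiketal 17, and loss of water gives 18.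

**8 from 1.** The C3 oxygen is traced back to the methyl group of 1 by enolate oxidation. The sequence is 1 to 2 (acetals on the two unchelated phenols), 2 to 3 (benzyl on the chelated phenol), 3 to 6 (α-hydroxylation through silyl enol ether 4 and silyloxy ketone 5), 6 to 7 (acetal on the new alcohol) and 7 to 8 (hydrogenolysis). A shorter sequence that oxidises 2 directly was weighed and dropped for three reasons:
- the free phenol would force dianion chemistry on the enolate;
- iodine(III) oxidants tend to close a five-membered furanone ring through the ortho phenoxide;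
- the later acetal formation would have to choose between the new primary alcohol and the phenol.

The benzyl ether removes all three doubts at the cost of two routine steps. It can leave by hydrogenolysis because no compound of this arm contains an alkene; the prenyl group lives only in 14.

**14 from 9 and 13.** The prenyl ether C–O bond is cut to phenol 12 and prenyl bromide 13. The hydroxyl of 12 is traced to the formyl group of 10 by aryl migration to oxygen (through formate 11), and 10 is the acetal of 9. In 9 the bromine is para to the hydroxyl, so the order acetal, then oxidation, then prenylation places the acetal-protected oxygen para and the prenyl ether meta to the future C1', as 19 requires. The peracid is used before the alkene exists.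

## Alternatives that were turned down

Alternative 1: The C3–C4 bond is cut, leading to dialdehyde A2, in which an A-ring salicylaldehyde oxygen carries an α-aryl acetaldehyde unit. In the forward step an N-heterocyclic carbene turns the aromatic aldehyde into an acyl anion equivalent, which adds to the aliphatic aldehyde and closes the oxygen ring to give the trans 3-hydroxychroman-4-one A1.
- For it: no metal and no gas, and the C3 hydroxyl is created by the bond-forming step itself, so no α-oxygenated ketone has to be prepared. On that point it is stronger than the chosen route.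
- Against it: A1 is two hydrogens too reduced. A C2–C3 dehydrogenation must follow in the presence of the prenyl alkene and two electron-rich rings, and it erases two stereocentres that the key step built for nothing.
- Against it: A2 is an α-aryl-α-aryloxy aldehyde. It is strongly enolisable and prone to aldol chemistry, and it is not short to make.
- Against it: the carbene must select the aromatic aldehyde as donor. The reverse polarity would put the ketone at C3 and the carbinol at C4.
- Comparison: the chosen route reaches the flavone oxidation level directly and forms three bonds where this one forms one.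

Alternative 2: The bonds C4a–C4, C4–C3 and O1–C2 are cut, so that C4 becomes carbon monoxide 15 between iodophenol A4 and B-ring alkyne A5. The forward step is a carbonylative Sonogashira coupling to ynone A6, followed by addition of the phenol to the triple bond to give flavone A3.
- For it: it is as convergent as the chosen route, it uses the same gas, and it is the better precedented carbonylation; neither partner needs an enolisable ketone. On precedent it is the stronger plan.
- Against it: A3 has no oxygen on C3. The hydroxyl would have to be added afterwards by epoxidation of the C2–C3 bond, which the more electron-rich prenyl alkene would outrun, or by C3 metalation and oxidation on a heavily functionalised chromone.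
- Against it: ring closure of A6 can also go 5-exo-dig, and A5 costs extra steps from an aldehyde or halide.
- Comparison: the chosen route accepts a less tested enolate partner, and in exchange nothing is oxidised after the prenyl group is in the molecule.

Alternative 3: Only the O1–C8a bond is cut, leading to acylcatechol A8, a 2-alkoxy-1,3-diketone whose A ring has no oxygen ortho to the acyl group. In the forward step, anodic two-electron oxidation gives o-quinone A9, and the enol oxygen adds to the ring carbon ortho to the acyl group to give A7 with the 6,7-diol already free.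
- For it: electrons are the only reagent, and ring A needs just the 3,4-dioxygen pattern because O1 arrives by C–H functionalisation. This is a simpler A-ring supply than the chosen route has.
- Against it: the step forms no C–C bond. The whole diketone skeleton must be built first by a crossed Claisen condensation, with a catechol protection that can be removed while the B-ring acetal and the prenyl ether stay.
- Against it: A9 is a very electrophilic acylquinone that solvent can intercept.
- Against it: A7 has one more donor oxygen on the ring than A8, so it should be oxidised at a lower potential than the substrate. Over-oxidation is built into the step.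
- Against it: the B ring and its alkene are also oxidisable at the anode.
- Comparison: the chosen route is redox-neutral from 8 and 14 onward and makes both C–C bonds and the C–O bond in one operation.

Key step: step 9

## Route

Step 1
Reactants: 1 2',4',5'-trihydroxyacetophenone
Product: 2 1-[2-hydroxy-4,5-bis(methoxymethoxy)phenyl]ethan-1-one
Conditions: MOMCl (2.2 equiv), i-Pr2NEt, CH2Cl2, 0 °C to rt
Reagents that add atoms: chloromethyl methyl ether, COCCl
Why: O-alkylation (MOM acetal formation) of the two unchelated phenols; the 2'-hydroxyl is hydrogen-bonded to the ketone carbonyl, is the least nucleophilic and stays free when the reagent is limited to two equivalents.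

Step 2
Reactants: 2 1-[2-hydroxy-4,5-bis(methoxymethoxy)phenyl]ethan-1-one
Product: 3 1-[2-(benzyloxy)-4,5-bis(methoxymethoxy)phenyl]ethan-1-one
Conditions: BnBr, K2CO3, DMF, 60 °C
Reagents that add atoms: benzyl bromide, BrCc1ccccc1
Why: Williamson ether synthesis on the chelated phenol, which needs carbonate in a dipolar aprotic solvent and warming; the benzyl ether lets the ketone be enolised as a simple mono-anion and leaves only one hydroxyl for the later acetal formation.

Step 3
Reactants: 3 1-[2-(benzyloxy)-4,5-bis(methoxymethoxy)phenyl]ethan-1-one
Product: 6 1-[2-(benzyloxy)-4,5-bis(methoxymethoxy)phenyl]-2-hydroxyethan-1-one, via silyl enol ether 4 (not isolated), via α-silyloxy ketone 5 (not isolated)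
Conditions: LiHMDS, TMSCl, THF, −78 °C; mCPBA, CH2Cl2, 0 °C; citric acid (cat.), MeOH, rt
Reagents that add atoms: 3-chloroperoxybenzoic acid, OOC(=O)c1cccc(Cl)c1 (the new oxygen); chlorotrimethylsilane, C[Si](C)(C)Cl (silicon stays only in 4 and 5)
Why: Rubottom oxidation: the methyl group is the only enolisable position, the silyl enol ether is far more nucleophilic than the arene and is epoxidised, a 1,4-silyl shift gives the α-silyloxy ketone, and mild acidic methanolysis frees the primary alcohol; no stereocentre is formed.

Step 4
Reactants: 6 1-[2-(benzyloxy)-4,5-bis(methoxymethoxy)phenyl]-2-hydroxyethan-1-one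
Product: 7 1-[2-(benzyloxy)-4,5-bis(methoxymethoxy)phenyl]-2-(methoxymethoxy)ethan-1-one
Conditions: MOMCl, i-Pr2NEt, CH2Cl2, 0 °C to rt
Reagents that add atoms: chloromethyl methyl ether, COCCl
Why: MOM acetal formation on the only free hydroxyl; an acetal is chosen for the C3 oxygen because, unlike an ester or a silyl group, it can neither migrate to the phenoxide nor leave from the enolate in the key step.

Step 5
Reactants: 7 1-[2-(benzyloxy)-4,5-bis(methoxymethoxy)phenyl]-2-(methoxymethoxy)ethan-1-one
Product: 8 1-[2-hydroxy-4,5-bis(methoxymethoxy)phenyl]-2-(methoxymethoxy)ethan-1-one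
Conditions: H2 (1 atm), 10% Pd/C, EtOAc, rt
Reagents that add atoms: none
Why: Hydrogenolysis of the benzyl aryl ether; MOM acetals are inert to it, the molecule has no alkene, and a short reaction at one atmosphere in ethyl acetate should leave the aryl ketone untouched.

Step 6
Reactants: 9 5-bromo-2-hydroxybenzaldehyde
Product: 10 5-bromo-2-(methoxymethoxy)benzaldehyde
Conditions: MOMCl, i-Pr2NEt, CH2Cl2, 0 °C to rt
Reagents that add atoms: chloromethyl methyl ether, COCCl
Why: MOM protection of the phenol; this oxygen is para to bromine and becomes the 4'-oxygen of the target.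

Step 7
Reactants: 10 5-bromo-2-(methoxymethoxy)benzaldehyde
Product: 12 5-bromo-2-(methoxymethoxy)phenol, via aryl formate 11 (not isolated)
Conditions: mCPBA, CH2Cl2, rt; aq. NaHCO3 wash; K2CO3 (cat.), MeOH, rt
Reagents that add atoms: 3-chloroperoxybenzoic acid, OOC(=O)c1cccc(Cl)c1
Why: Baeyer–Villiger (Dakin-type) oxidation of an ortho-alkoxybenzaldehyde: in the Criegee intermediate the electron-rich aryl group migrates in preference to hydride, and methanolysis of the formate frees the phenol; the peracid is used before any alkene is present.

Step 8
Reactants: 12 5-bromo-2-(methoxymethoxy)phenol; 13 1-bromo-3-methylbut-2-ene (prenyl bromide)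
Product: 14 4-bromo-1-(methoxymethoxy)-2-[(3-methylbut-2-en-1-yl)oxy]benzene
Conditions: K2CO3, DMF, rt
Reagents that add atoms: none
Why: Williamson ether synthesis by SN2 attack of the phenoxide at the primary allylic carbon; the hindered tertiary terminus makes SN2' attack negligible.

Step 9
Reactants: 8 1-[2-hydroxy-4,5-bis(methoxymethoxy)phenyl]-2-(methoxymethoxy)ethan-1-one; 14 4-bromo-1-(methoxymethoxy)-2-[(3-methylbut-2-en-1-yl)oxy]benzene; 15 carbon monoxide
Product: 18 3,6,7-tris(methoxymethoxy)-2-{4-(methoxymethoxy)-3-[(3-methylbut-2-en-1-yl)oxy]phenyl}-4H-chromen-4-one, via 2-alkoxy-1,3-diketone 16 (not isolated), via 2-hydroxyflavanone hemiketal 17 (not isolated)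
Conditions: Pd(OAc)2 (5 mol %), dppb (6 mol %), DBU (3 equiv), CO (5 bar), DMSO, 100 °C; then AcOH, NaOAc, 60 °C
Reagents that add atoms: none
Why: Proposed new method: the closest known reaction type is the palladium-catalysed carbonylative α-arylation of ketones to 1,3-diketones, which with 2-hydroxyacetophenones and aryl bromides gives flavones in one pot, and the untested element is an α-alkoxy ketone as the enolate partner. Palladium(0) should add oxidatively to the C–Br bond of 14, the aryl–palladium species inserts CO, and the aroyl–palladium species is captured at carbon by the enolate of 8 to give diketone 16 (bonds C2–C1' and C2–C3). If the phenoxide of 8 captures it instead, the aryl ester that results should undergo a Baker–Venkataraman O-to-C acyl shift under DBU at this temperature to the same 16, so O- versus C-acylation need not be controlled. The α-acetal oxygen makes the CH2 group somewhat more acidic than in the parent acetophenone and cannot be expelled from the enolate, which is why this substituent should be tolerated. The phenol then adds to the new aroyl carbonyl in a 6-exo-trig closure to hemiketal 17 (bond O1–C2), and loss of water across C2–C3, completed in buffered acetic acid, gives the pyranone. The stereocentres of 16 and 17 are transient and 18 has none. The step needs CO insertion to outrun direct α-arylation, which the chelating diphosphine, the CO pressure and the electron-rich aryl group on palladium favour. It also needs the prenyl ether to resist ionisation by palladium(0), which its trisubstituted alkene and poor phenoxide leaving group make slow next to oxidative addition into C–Br.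

Step 10
Reactants: 18 3,6,7-tris(methoxymethoxy)-2-{4-(methoxymethoxy)-3-[(3-methylbut-2-en-1-yl)oxy]phenyl}-4H-chromen-4-one
Product: 19 3,6,7-trihydroxy-2-{4-hydroxy-3-[(3-methylbut-2-en-1-yl)oxy]phenyl}-4H-chromen-4-one
Conditions: HCl (ca. 1 M) in MeOH–THF, 0 °C to rt, under argon, stopped at full conversion
Reagents that add atoms: none
Why: Acid-catalysed transacetalisation: each MOM group leaves as a methoxymethyl oxocarbenium ion that methanol traps, whereas the prenyl ether would have to ionise to a much less stabilised allyl cation, so dilute acid at or below room temperature should remove all four acetals first.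

## Compound list

1 | 2',4',5'-trihydroxyacetophenone | CC(=O)c1cc(O)c(O)cc1O | starting material
2 | 1-[2-hydroxy-4,5-bis(methoxymethoxy)phenyl]ethan-1-one | CC(=O)c1cc(OCOC)c(OCOC)cc1O | intermediate
3 | 1-[2-(benzyloxy)-4,5-bis(methoxymethoxy)phenyl]ethan-1-one | CC(=O)c1cc(OCOC)c(OCOC)cc1OCc1ccccc1 | intermediate
4 | trimethylsilyl enol ether of 3, {1-[2-(benzyloxy)-4,5-bis(methoxymethoxy)phenyl]ethenyl}oxy(trimethyl)silane | C=C(O[Si](C)(C)C)c1cc(OCOC)c(OCOC)cc1OCc1ccccc1 | intermediate
5 | 1-[2-(benzyloxy)-4,5-bis(methoxymethoxy)phenyl]-2-[(trimethylsilyl)oxy]ethan-1-one | C[Si](C)(C)OCC(=O)c1cc(OCOC)c(OCOC)cc1OCc1ccccc1 | intermediate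
6 | 1-[2-(benzyloxy)-4,5-bis(methoxymethoxy)phenyl]-2-hydroxyethan-1-one | OCC(=O)c1cc(OCOC)c(OCOC)cc1OCc1ccccc1 | intermediate
7 | 1-[2-(benzyloxy)-4,5-bis(methoxymethoxy)phenyl]-2-(methoxymethoxy)ethan-1-one | COCOCC(=O)c1cc(OCOC)c(OCOC)cc1OCc1ccccc1 | intermediate
8 | 1-[2-hydroxy-4,5-bis(methoxymethoxy)phenyl]-2-(methoxymethoxy)ethan-1-one | COCOCC(=O)c1cc(OCOC)c(OCOC)cc1O | intermediate
9 | 5-bromo-2-hydroxybenzaldehyde (5-bromosalicylaldehyde) | O=Cc1cc(Br)ccc1O | starting material
10 | 5-bromo-2-(methoxymethoxy)benzaldehyde | COCOc1ccc(Br)cc1C=O | intermediate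
11 | 5-bromo-2-(methoxymethoxy)phenyl formate | O=COc1cc(Br)ccc1OCOC | intermediate
12 | 5-bromo-2-(methoxymethoxy)phenol | COCOc1ccc(Br)cc1O | intermediate
13 | 1-bromo-3-methylbut-2-ene (prenyl bromide) | CC(C)=CCBr | starting material
14 | 4-bromo-1-(methoxymethoxy)-2-[(3-methylbut-2-en-1-yl)oxy]benzene | COCOc1ccc(Br)cc1OCC=C(C)C | intermediate
15 | carbon monoxide | [C-]#[O+] | starting material
16 | 1-[2-hydroxy-4,5-bis(methoxymethoxy)phenyl]-2-(methoxymethoxy)-3-{4-(methoxymethoxy)-3-[(3-methylbut-2-en-1-yl)oxy]phenyl}propane-1,3-dione (racemic at C2, enolisable) | COCOC(C(=O)c1cc(OCOC)c(OCOC)cc1O)C(=O)c1ccc(OCOC)c(OCC=C(C)C)c1 | intermediate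
17 | 2-hydroxy-3,6,7-tris(methoxymethoxy)-2-{4-(methoxymethoxy)-3-[(3-methylbut-2-en-1-yl)oxy]phenyl}-2,3-dihydro-4H-chromen-4-one (racemic mixture of diastereomers) | COCOC1C(=O)c2cc(OCOC)c(OCOC)cc2OC1(O)c1ccc(OCOC)c(OCC=C(C)C)c1 | intermediate
18 | 3,6,7-tris(methoxymethoxy)-2-{4-(methoxymethoxy)-3-[(3-methylbut-2-en-1-yl)oxy]phenyl}-4H-chromen-4-one | CC(C)=CCOc1cc(-c2oc3cc(OCOC)c(OCOC)cc3c(=O)c2OCOC)ccc1OCOC | intermediate
19 | 3,6,7-trihydroxy-2-{4-hydroxy-3-[(3-methylbut-2-en-1-yl)oxy]phenyl}-4H-chromen-4-one | CC(C)=CCOc1cc(-c2oc3cc(O)c(O)cc3c(=O)c2O)ccc1O | target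

## Step count and least certain steps

Total: 10 steps. Longest linear sequence: 7 steps (steps 1 to 5, 9 and 10). The bromide arm is 3 steps (steps 6 to 8).

**Step 9 (key step, proposed new method).** Several processes could defeat it:
- slow oxidative addition of the electron-rich bromide under CO, leading to catalyst precipitation;
- arylation of the enolate without CO uptake;
- an acyl shift that stops at the aryl ester, because the receiving carbon is substituted;
- cleavage of the 2-alkoxy-1,3-diketone or of the acyl–palladium species by the water that the ring closure releases;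
- ionisation of the prenyl ether by palladium(0), with loss or transfer of the prenyl group.

Fallback with known chemistry, setting out from 14 and 8 and rejoining the route at 16 and then 18: bromine–lithium exchange on 14 (n-BuLi, THF, −78 °C) and quenching with carbon dioxide would give 4-(methoxymethoxy)-3-[(3-methylbut-2-en-1-yl)oxy]benzoic acid F1. Carbodiimide esterification of F1 with the phenol of 8 (EDC, DMAP, CH2Cl2) would give 2-[(methoxymethoxy)acetyl]-4,5-bis(methoxymethoxy)phenyl 4-(methoxymethoxy)-3-[(3-methylbut-2-en-1-yl)oxy]benzoate F2. LiHMDS in THF would then effect the Baker–Venkataraman rearrangement to 16, and AcOH/NaOAc would close and dehydrate it through 17 to 18. This is the classical route to 3-alkoxyflavones and uses no palladium.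

**Step 10.** The risks are loss of the prenyl group by acid ionisation, C-prenylation of the freed electron-rich rings by the resulting cation, and air oxidation of the liberated catechol. Fallback from 18 back to 19 without Brønsted acid: TMSOTf with 2,2'-bipyridyl in CH2Cl2 at 0 °C exchanges aryl MOM ethers for silyl ethers through a pyridinium-trapped methoxymethyl group. This would give 2-{3-[(3-methylbut-2-en-1-yl)oxy]-4-[(trimethylsilyl)oxy]phenyl}-3,6,7-tris[(trimethylsilyl)oxy]-4H-chromen-4-one F3, which water hydrolyses to 19.

**Step 3.** The risks are Baeyer–Villiger oxidation of the aryl ketone or oxidation of the trialkoxy ring by the peracid, and hydrolysis of the silyl enol ether back to 3 before it is oxidised. Fallback from 3 (through 4) back to 6, with the oxygen introduced as a nucleophile: NBS on silyl enol ether 4 would give 1-[2-(benzyloxy)-4,5-bis(methoxymethoxy)phenyl]-2-bromoethan-1-one F4. Potassium acetate in DMF would displace bromide to give 2-[2-(benzyloxy)-4,5-bis(methoxymethoxy)phenyl]-2-oxoethyl acetate F5, and K2CO3 in methanol would release 6.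

**Step 5.** The risk is over-reduction of the aryl ketone, which becomes more prone to reduction and benzylic hydrogenolysis once the ortho phenol is free. Fallback from 2 back to 8 with an allyl ether in place of benzyl:
- allyl bromide and K2CO3 would give 1-[4,5-bis(methoxymethoxy)-2-(prop-2-en-1-yloxy)phenyl]ethan-1-one F6;
- the Rubottom sequence of step 3 would pass through trimethylsilyl enol ether F7 and 1-[4,5-bis(methoxymethoxy)-2-(prop-2-en-1-yloxy)phenyl]-2-[(trimethylsilyl)oxy]ethan-1-one F8 to 1-[4,5-bis(methoxymethoxy)-2-(prop-2-en-1-yloxy)phenyl]-2-hydroxyethan-1-one F9, the terminal alkene being far less reactive to peracid than the silyl enol ether;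
- MOMCl and i-Pr2NEt would give 1-[4,5-bis(methoxymethoxy)-2-(prop-2-en-1-yloxy)phenyl]-2-(methoxymethoxy)ethan-1-one F10;
- Pd(PPh3)4 with morpholine would remove the allyl group to give 8 without any reducing agent.

## Further compounds

F1 | step 9 | 4-(methoxymethoxy)-3-[(3-methylbut-2-en-1-yl)oxy]benzoic acid | OC(=O)c1ccc(OCOC)c(OCC=C(C)C)c1
F2 | step 9 | 2-[(methoxymethoxy)acetyl]-4,5-bis(methoxymethoxy)phenyl 4-(methoxymethoxy)-3-[(3-methylbut-2-en-1-yl)oxy]benzoate | COCOCC(=O)c1cc(OCOC)c(OCOC)cc1OC(=O)c1ccc(OCOC)c(OCC=C(C)C)c1
F3 | step 10 | 2-{3-[(3-methylbut-2-en-1-yl)oxy]-4-[(trimethylsilyl)oxy]phenyl}-3,6,7-tris[(trimethylsilyl)oxy]-4H-chromen-4-one | CC(C)=CCOc1cc(-c2oc3cc(O[Si](C)(C)C)c(O[Si](C)(C)C)cc3c(=O)c2O[Si](C)(C)C)ccc1O[Si](C)(C)C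
F4 | step 3 | 1-[2-(benzyloxy)-4,5-bis(methoxymethoxy)phenyl]-2-bromoethan-1-one | BrCC(=O)c1cc(OCOC)c(OCOC)cc1OCc1ccccc1
F5 | step 3 | 2-[2-(benzyloxy)-4,5-bis(methoxymethoxy)phenyl]-2-oxoethyl acetate | CC(=O)OCC(=O)c1cc(OCOC)c(OCOC)cc1OCc1ccccc1
F6 | step 5 | 1-[4,5-bis(methoxymethoxy)-2-(prop-2-en-1-yloxy)phenyl]ethan-1-one | CC(=O)c1cc(OCOC)c(OCOC)cc1OCC=C
F7 | step 5 | trimethylsilyl enol ether of F6, {1-[4,5-bis(methoxymethoxy)-2-(prop-2-en-1-yloxy)phenyl]ethenyl}oxy(trimethyl)silane | C=C(O[Si](C)(C)C)c1cc(OCOC)c(OCOC)cc1OCC=C
F8 | step 5 | 1-[4,5-bis(methoxymethoxy)-2-(prop-2-en-1-yloxy)phenyl]-2-[(trimethylsilyl)oxy]ethan-1-one | C[Si](C)(C)OCC(=O)c1cc(OCOC)c(OCOC)cc1OCC=C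
F9 | step 5 | 1-[4,5-bis(methoxymethoxy)-2-(prop-2-en-1-yloxy)phenyl]-2-hydroxyethan-1-one | OCC(=O)c1cc(OCOC)c(OCOC)cc1OCC=C
F10 | step 5 | 1-[4,5-bis(methoxymethoxy)-2-(prop-2-en-1-yloxy)phenyl]-2-(methoxymethoxy)ethan-1-one | COCOCC(=O)c1cc(OCOC)c(OCOC)cc1OCC=C
A1 | alternative 1 | (2R*,3R*)-3-hydroxy-6,7-bis(methoxymethoxy)-2-{4-(methoxymethoxy)-3-[(3-methylbut-2-en-1-yl)oxy]phenyl}chroman-4-one (racemic, trans, one enantiomer drawn) | COCOc1ccc(cc1OCC=C(C)C)[C@@H]1[C@H](C(=O)c2cc(OCOC)c(OCOC)cc2O1)O
A2 | alternative 1 | 4,5-bis(methoxymethoxy)-2-(1-{4-(methoxymethoxy)-3-[(3-methylbut-2-en-1-yl)oxy]phenyl}-2-oxoethoxy)benzaldehyde (racemic) | O=CC(Oc1cc(OCOC)c(OCOC)cc1C=O)c1ccc(OCOC)c(OCC=C(C)C)c1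
A3 | alternative 2 | 6,7-bis(methoxymethoxy)-2-{4-(methoxymethoxy)-3-[(3-methylbut-2-en-1-yl)oxy]phenyl}-4H-chromen-4-one | CC(C)=CCOc1cc(-c2cc(=O)c3cc(OCOC)c(OCOC)cc3o2)ccc1OCOC
A4 | alternative 2 | 2-iodo-4,5-bis(methoxymethoxy)phenol | Oc1cc(OCOC)c(OCOC)cc1I
A5 | alternative 2 | 4-ethynyl-1-(methoxymethoxy)-2-[(3-methylbut-2-en-1-yl)oxy]benzene | C#Cc1ccc(OCOC)c(OCC=C(C)C)c1
A6 | alternative 2 | 1-[2-hydroxy-4,5-bis(methoxymethoxy)phenyl]-3-{4-(methoxymethoxy)-3-[(3-methylbut-2-en-1-yl)oxy]phenyl}prop-2-yn-1-one | O=C(C#Cc1ccc(OCOC)c(OCC=C(C)C)c1)c1cc(OCOC)c(OCOC)cc1O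
A7 | alternative 3 | 6,7-dihydroxy-3-(methoxymethoxy)-2-{4-(methoxymethoxy)-3-[(3-methylbut-2-en-1-yl)oxy]phenyl}-4H-chromen-4-one | CC(C)=CCOc1cc(-c2oc3cc(O)c(O)cc3c(=O)c2OCOC)ccc1OCOC
A8 | alternative 3 | 1-(3,4-dihydroxyphenyl)-2-(methoxymethoxy)-3-{4-(methoxymethoxy)-3-[(3-methylbut-2-en-1-yl)oxy]phenyl}propane-1,3-dione (racemic, enolisable) | COCOC(C(=O)c1ccc(O)c(O)c1)C(=O)c1ccc(OCOC)c(OCC=C(C)C)c1
A9 | alternative 3 | 1-(3,4-dioxocyclohexa-1,5-dien-1-yl)-2-(methoxymethoxy)-3-{4-(methoxymethoxy)-3-[(3-methylbut-2-en-1-yl)oxy]phenyl}propane-1,3-dione (o-quinone of A8) | COCOC(C(=O)C1=CC(=O)C(=O)C=C1)C(=O)c1ccc(OCOC)c(OCC=C(C)C)c1
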